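**Plan**

1. The retrosynthesis cuts the C6–C7 bond of the undecan-2-yl chain (between the fifth and sixth CH2 counted from the ring). This gives two acids, 6-(6-methoxy-3,5-dimethyl-4-oxo-4H-pyran-2-yl)hexanoic acid and (S)-6-acetoxyheptanoic acid, to be joined by a mixed Kolbe electrolysis in which both CO2H helpers leave as CO2.
2. Enabling feature: C6 and C7 are unbranched CH2 carbons inside a (CH2)9 tether, four CH2 from ring carbon C2 of the 4-pyranone and three CH2 from the acetoxy-bearing C2 stereocentre. Both radicals are therefore unstabilised primary alkyl radicals that couple instead of being oxidised further, and neither the ring nor the stereocentre takes part.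
3. Pyranone half: the ring C2–C3 bond is cut first (γ-acylation of a β-keto ester dianion by a pimelic half-ester), then O1–C6 (lactonisation to the 4-hydroxy-2-pyranone), then O–CH3 (regioselective O-methylation to the 2-methoxy-4-pyranone); ester hydrolysis frees the acid.
4. Acetate half: (S)-propylene oxide is opened at CH2 by pent-4-enylmagnesium bromide, the alcohol is acetylated, and the terminal alkene is cleaved oxidatively to the acid.
5. Forward order: the ring is built in steps 1–4, the side-chain acid in parallel in steps 5–7, and the chain is joined last in step 8.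
6. Stereochemistry: the single stereocentre comes from commercial (S)-propylene oxide, and its C–O bond is never broken.

Key step: step 8

Remark: the diketo ester 5 should form as a mixture of diastereomers and keto–enol tautomers; both of its stereocentres disappear on ring closure, so it is written without configuration.

**Route**

Step 1
Reactants: 1 7-methoxy-7-oxoheptanoic acid (monomethyl pimelate); 2 methyl 2-methyl-3-oxopentanoate
Product: 5 dimethyl 2,4-dimethyl-3,5-dioxoundecanedioate, via acyl imidazole 3 (not isolated), via dilithium dienolate 4 (not isolated)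
Conditions: 1, CDI (1.05 equiv), THF, rt (gives 3); separately 2 (3 equiv), LDA (6 equiv), THF, −78 → 0 °C (gives 4); add 3 at −78 °C; 1 M HCl
Reagents that add atoms: none
Why: Claisen-type γ-acylation of a β-keto ester dianion, in which the terminal carbanion of 4 is the more nucleophilic site and the acyl imidazole is far more electrophilic than the remote methyl ester at −78 °C, so C-acylation should give the 3,5-dioxo ester carrying all carbons of the pyranone half.

Step 2
Reactants: 5 dimethyl 2,4-dimethyl-3,5-dioxoundecanedioate
Product: 6 methyl 6-(4-hydroxy-3,5-dimethyl-2-oxo-2H-pyran-6-yl)hexanoate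
Conditions: DBU (2 equiv), toluene, 80 °C; 1 M HCl wash
Reagents that add atoms: none
Why: Base-mediated lactonisation, the standard cyclisation of 3,5-dioxo esters to 4-hydroxy-2-pyranones, in which the C5 enolate oxygen attacks the C1 ester (six-membered ring) and methoxide is lost; the remote ester cannot close a comparable ring.

Step 3
Reactants: 6 methyl 6-(4-hydroxy-3,5-dimethyl-2-oxo-2H-pyran-6-yl)hexanoate
Product: 7 methyl 6-(6-methoxy-3,5-dimethyl-4-oxo-4H-pyran-2-yl)hexanoate
Conditions: MeOTf (1.5 equiv), CH2Cl2, 0 °C → rt; aq. NaHCO3
Reagents that add atoms: methyl trifluoromethanesulfonate, COS(=O)(=O)C(F)(F)F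
Why: O-methylation of the neutral 4-hydroxy-2-pyranone by a hard, non-basic methylating agent should occur at its most basic and least hindered oxygen, the lactone carbonyl (the 4-OH lies between two methyl groups), and loss of the 4-OH proton from the 2-methoxypyrylium ion gives the 2-methoxy-4-pyranone, the standard regioselective entry to this ring.

Step 4
Reactants: 7 methyl 6-(6-methoxy-3,5-dimethyl-4-oxo-4H-pyran-2-yl)hexanoate
Product: 8 6-(6-methoxy-3,5-dimethyl-4-oxo-4H-pyran-2-yl)hexanoic acid
Conditions: LiOH·H2O (1.5 equiv), THF/H2O 3:1, 0 °C; 1 M HCl to pH 3–4 at 0 °C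
Reagents that add atoms: lithium hydroxide, [Li+].[OH-]
Why: Saponification of an unhindered primary-alkyl methyl ester should be much faster at 0 °C than hydroxide addition–elimination at C6 of the pyranone, a vinylogous carbonate carbon deactivated by the aromatic ring, and brief cold acidification should not isomerise the methoxypyranone.

Step 5
Reactants: 9 5-bromopent-1-ene; 10 (S)-2-methyloxirane ((S)-propylene oxide)
Product: 12 (S)-oct-7-en-2-ol, via pent-4-enylmagnesium bromide 11 (not isolated)
Conditions: 9 (1.3 equiv), Mg, THF, rt → 40 °C; CuI (10 mol%), 10, −30 → 0 °C; cold 1 M HCl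
Reagents that add atoms: none
Why: Copper-catalysed SN2 opening of a terminal epoxide by a primary Grignard reagent at the unsubstituted CH2; the C–O bond of the stereocentre is not touched, so the (S) configuration of 10 is carried over unchanged.

Step 6
Reactants: 12 (S)-oct-7-en-2-ol
Product: 13 (S)-oct-7-en-2-yl acetate
Conditions: Ac2O (1.5 equiv), pyridine, DMAP (5 mol%), CH2Cl2, 0 °C → rt
Reagents that add atoms: acetic anhydride, CC(=O)OC(C)=O
Why: DMAP-catalysed acylation of a secondary alcohol at oxygen, which leaves the C–O bond and hence the configuration intact.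

Step 7
Reactants: 13 (S)-oct-7-en-2-yl acetate
Product: 14 (S)-6-acetoxyheptanoic acid
Conditions: RuCl3·xH2O (2 mol%), NaIO4 (4.1 equiv), CCl4/MeCN/H2O 2:2:3, rt
Reagents that add atoms: sodium periodate, [Na+].[O-]I(=O)(=O)=O
Why: Ruthenium tetroxide cleavage of a terminal alkene to the carboxylic acid with loss of the terminal carbon; the secondary acetate is inert and the stereocentre is four carbons from the reacting site.

Step 8
Reactants: 8 6-(6-methoxy-3,5-dimethyl-4-oxo-4H-pyran-2-yl)hexanoic acid; 14 (S)-6-acetoxyheptanoic acid
Product: 15 (S)-11-(6-methoxy-3,5-dimethyl-4-oxo-4H-pyran-2-yl)undecan-2-yl acetate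
Conditions: undivided cell, smooth Pt anode and Pt cathode, MeOH, 8 (1 equiv), 14 (5 equiv), NaOMe (5 mol% of total CO2H), constant current ca. 0.2 A cm−2, 25–35 °C, ca. 1.3 F per mol CO2H, stopped while still slightly acidic
Reagents that add atoms: none
Why: At a smooth platinum anode at high current density both carboxylates are oxidised by one electron, the acyloxy radicals lose CO2, and the 5-(pyranonyl)pentyl and (S)-5-acetoxyhexyl radicals combine at the electrode surface to form the C6–C7 bond of the undecan-2-yl chain. The closest known reaction type is the mixed (crossed) Kolbe electrolysis of two ω-functionalised alkanoic acids, long used to assemble unbranched chains that carry remote esters and acetoxy groups. No ring is closed and no stereocentre is created; the C–OAc stereocentre lies four carbons from the radical centre, belongs to no bond made or broken, and a 1,5-hydrogen shift to it should be far slower than radical coupling at the anode and could not lead to the product in any case. The step needs radical coupling rather than further oxidation to a cation (Hofer–Moest pathway), which is secured by both radicals being unbranched primary CH2 radicals without an α-heteroatom or α-branch, together with platinum, weakly acidic methanol and a low degree of neutralisation. It also needs cross- rather than homo-coupling of the valuable acid 8, which is secured statistically by the fivefold excess of the cheap acid 14, whose neutral symmetrical dimer should be separable by chromatography. The pyranone and the acetate are expected to survive because the adsorbed carboxylate layer shields other groups from the anode and the excess acid keeps the medium buffered.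

**Compound list**

1 | 7-methoxy-7-oxoheptanoic acid (monomethyl pimelate) | COC(=O)CCCCCC(=O)O | starting material
2 | methyl 2-methyl-3-oxopentanoate | CCC(=O)C(C)C(=O)OC | starting material
3 | methyl 7-(1H-imidazol-1-yl)-7-oxoheptanoate (acyl imidazole of 1, formed in situ) | COC(=O)CCCCCC(=O)n1ccnc1 | intermediate
4 | dilithium 1-methoxy-2-methylpenta-1,3-diene-1,3-diolate (dianion of 2, formed in situ) | [Li+].[Li+].COC([O-])=C(C)C([O-])=CC | intermediate
5 | dimethyl 2,4-dimethyl-3,5-dioxoundecanedioate | COC(=O)C(C)C(=O)C(C)C(=O)CCCCCC(=O)OC | intermediate
6 | methyl 6-(4-hydroxy-3,5-dimethyl-2-oxo-2H-pyran-6-yl)hexanoate | COC(=O)CCCCCc1oc(=O)c(C)c(O)c1C | intermediate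
7 | methyl 6-(6-methoxy-3,5-dimethyl-4-oxo-4H-pyran-2-yl)hexanoate | COC(=O)CCCCCc1oc(OC)c(C)c(=O)c1C | intermediate
8 | 6-(6-methoxy-3,5-dimethyl-4-oxo-4H-pyran-2-yl)hexanoic acid | COc1oc(CCCCCC(=O)O)c(C)c(=O)c1C | intermediate
9 | 5-bromopent-1-ene | C=CCCCBr | starting material
10 | (S)-2-methyloxirane ((S)-propylene oxide) | C[C@H]1CO1 | starting material
11 | pent-4-enylmagnesium bromide (formed in situ) | C=CCCC[Mg]Br | intermediate
12 | (S)-oct-7-en-2-ol | C=CCCCC[C@H](C)O | intermediate
13 | (S)-oct-7-en-2-yl acetate | C=CCCCC[C@H](C)OC(C)=O | intermediate
14 | (S)-6-acetoxyheptanoic acid | OC(=O)CCCC[C@H](C)OC(C)=O | intermediate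
15 | (S)-11-(6-methoxy-3,5-dimethyl-4-oxo-4H-pyran-2-yl)undecan-2-yl acetate | COc1oc(CCCCCCCCC[C@H](C)OC(C)=O)c(C)c(=O)c1C | target

**Count and risks**

Total steps: 8. Longest linear sequence: 5 steps (steps 1, 2, 3, 4 and 8).

Steps most likely to fail:

Step 8. The electron-rich pyranone may be oxidised at the anode or foul it, or homo-coupling and radical disproportionation may outrun the cross-coupling, so that little cross product forms. The fallback sets out from 8 and 14 and comes back at 15. Each acid is converted with N-hydroxyphthalimide, DIC and catalytic DMAP in CH2Cl2 into its redox-active ester, 1,3-dioxoisoindolin-2-yl 6-(6-methoxy-3,5-dimethyl-4-oxo-4H-pyran-2-yl)hexanoate F1 and 1,3-dioxoisoindolin-2-yl (S)-6-acetoxyheptanoate F2. The two esters are then joined by the known nickel-catalysed electroreductive doubly decarboxylative Csp3–Csp3 coupling (Ni(II) salt with a polypyridine ligand, sacrificial anode, DMF, F2 in excess). This forms the same bond at reducing instead of oxidising potential and should give 15 directly.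

Step 1. Proton transfer from the acidic product or from imidazole may quench the dianion, and O-acylation or attack on the remote ester may compete with γ-C-acylation. The fallback sets out from dianion 4 (made from 2 as in step 1) and comes back at 5. An aldol addition of 4 to methyl 7-oxoheptanoate in THF at −78 °C should give dimethyl 5-hydroxy-2,4-dimethyl-3-oxoundecanedioate F3, and oxidation of the secondary alcohol with Dess–Martin periodinane in CH2Cl2 should give 5.

Step 3. Methylation may take place at the 4-oxygen as well as at the lactone carbonyl oxygen, eroding the regioselectivity for the 2-methoxy-4-pyranone. The fallback sets out from Grignard reagent 11 (made from 9 as in step 5) and comes back at 7; it uses a pyranone that carries the methoxy group from the start, so no ambident alkylation is needed. Dimethyl 3-oxopentanedioate is C-methylated twice (MeI, K2CO3, acetone) to dimethyl 2,4-dimethyl-3-oxopentanedioate F4, which is cyclodehydrated in fuming sulfuric acid to the symmetrical 2,6-dimethoxy-3,5-dimethyl-4H-pyran-4-one F5. Addition of 11 at C2 with loss of methoxide (THF, −78 → 0 °C) should give 2-methoxy-3,5-dimethyl-6-(pent-4-en-1-yl)-4H-pyran-4-one F6. Cross-metathesis with methyl acrylate (Grubbs second-generation catalyst, CH2Cl2, 40 °C) should give methyl (E)-6-(6-methoxy-3,5-dimethyl-4-oxo-4H-pyran-2-yl)hex-2-enoate F7, and hydrogenation (H2, Pd/C, EtOAc) should give 7.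

**Further compounds**

F1 | step 8 | 1,3-dioxoisoindolin-2-yl 6-(6-methoxy-3,5-dimethyl-4-oxo-4H-pyran-2-yl)hexanoate | COc1oc(CCCCCC(=O)ON2C(=O)c3ccccc3C2=O)c(C)c(=O)c1C
F2 | step 8 | 1,3-dioxoisoindolin-2-yl (S)-6-acetoxyheptanoate | O=C(CCCC[C@H](C)OC(C)=O)ON1C(=O)c2ccccc2C1=O
F3 | step 1 | dimethyl 5-hydroxy-2,4-dimethyl-3-oxoundecanedioate | COC(=O)C(C)C(=O)C(C)C(O)CCCCCC(=O)OC
F4 | step 3 | dimethyl 2,4-dimethyl-3-oxopentanedioate | COC(=O)C(C)C(=O)C(C)C(=O)OC
F5 | step 3 | 2,6-dimethoxy-3,5-dimethyl-4H-pyran-4-one | COc1oc(OC)c(C)c(=O)c1C
F6 | step 3 | 2-methoxy-3,5-dimethyl-6-(pent-4-en-1-yl)-4H-pyran-4-one | COc1oc(CCCC=C)c(C)c(=O)c1C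
F7 | step 3 | methyl (E)-6-(6-methoxy-3,5-dimethyl-4-oxo-4H-pyran-2-yl)hex-2-enoate | COC(=O)/C=C/CCCc1oc(OC)c(C)c(=O)c1C
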